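**Numbering and conventions.** Drimane numbering is used throughout: ring A = C1–C5 and C10, ring B = C5–C10, gem-dimethyl on C4, methyl C15 on C10, C11 on C9, C12 on C8. β is the face of the C10 methyl, α the face of H5 in the target.

## Analysis of the target

Target 21 is a drimane: a trans-fused decalin with a gem-dimethyl group at C4, an angular methyl at C10, carboxyl groups C12 on C8 and C11 on C9, and a (2E,4E,6E)-octatrienoate on the C6 oxygen. Its five stereocentres (C5, C6, C8, C9, C10; 1S,2S,4R,4aS,8aS in naphthalene numbering) are related as follows: H5 is α and trans to the β methyl on C10, while O6, C12 and C11 are all β. O6, C12 and the C10 methyl are therefore all axial on one face of ring B, and C11 is equatorial. This triaxial arrangement is the less stable one at C8. It also makes the 6β-oxygen hard to acylate and prone to close a γ-lactone onto C12 whenever it is free next to an acyl donor. The trienoate does not survive hydrogenation, strong oxidants or strong nucleophiles, so it must come late and the diacid must be unveiled under mild conditions. The hard points are the enantioselective construction of the quaternary C10 next to the C4 gem-dimethyl group, the cis-β,β placement of two carboxyl carbons with C8 axial, and the order of events around O6. The strategy rests on ring B: oxygen at C6 and one-carbon branches at C8 and C10 map onto a carbonyl and the two methyl groups of 2,6-dimethyl-1,4-benzoquinone 1, and the C5–C10 bond is one of its two homotopic methyl-bearing alkenes, across which ring A can be annulated.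

## Retrosynthetic reasoning

21 ⇒ 20 ⇒ 17 + 18. The two carboxyl groups are released last from tert-butyl esters by acid, which the trienoate tolerates. Before that, the C6–O acyl bond is cut. The acylation is placed after every reductive and oxidative step. It is run on a di-tert-butyl ester because a tert-butyl ester at C12 is too poor an acyl donor to be captured by the syn-axial 6β-hydroxyl.

17 ⇒ 16 ⇒ 15 ⇒ 13. No skeletal bond is cut here; the C12 oxidation level is adjusted. Diacid 15 is traced to the cis-fused lactone 13, in which C12 is still a CH2–O group and O6 is a silyl ether. The lactone holds C8 and C9 in the cis-β,β arrangement, and once it is opened in base the freed primary alcohol can be oxidised while no alkene is present.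

13 ⇒ 12. The C8–H and C9–H bonds are cut together. Syn addition of hydrogen to the α face of a C8=C9 butenolide, with the β face closed by the C10 methyl and the 6β-silyloxy group, sets both centres at once. It gives the axial C12 that equilibration would never give.

12 ⇒ 10 ⇒ 9. The lactone C11–O bond and the C12–O bond are cut. A C7=C8 alkene bearing the C12 methyl is the right substrate for allylic oxidation. Its more substituted end carries a methyl and a methine, so the methyl is attacked, whereas a C8=C9 alkene would offer the ring methylene C7 as a competitor.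

9 ⇒ 8 ⇒ 7. The C6–H bond is cut. A C6 ketone in a trans-fused 4,4,10-trimethyl decalin is reduced from the α face and gives the axial 6β-alcohol needed.

7 ⇒ 6. C5 is epimerised and the alkene is moved. The cis-fused cycloadduct itself is not expected to epimerise usefully. While C7 and C9 are trigonal, the cis isomer can turn C4 into an axial position on ring B, which avoids the clash of the C4 and C10 methyl groups and the eclipsing of the C6 carbonyl with the gem-dimethyl group. The equilibration is therefore placed at the keto ester stage. There the alkene moves into conjugation with the C6 ketone, C9 becomes tetrahedral, and the cis isomer then has to press an axial C4 methyl against C9 and its substituent.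

6 ⇒ 5 ⇒ 3. The C9–C11 bond is cut. C11 is the one carbon absent from the cycloadduct; it is introduced on the C9 carbonyl through its enol triflate. The enolate is generated regiospecifically by conjugate hydride addition to the enedione, so that the C6 ketone is kept for the later epimerisation.

3 ⇒ 1 + 2. The C1–C10 and C4–C5 bonds are cut. A [4+2] cycloaddition between one alkene of 1 and diene 2 forms ring A and the quaternary C10 in one step from two commercial compounds. The forward reaction has to choose one face (enantioselectivity) and one orientation, and it has to overcome the low reactivity of a diene with a cis terminal methyl group.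

## Alternatives that were turned down

Alternative 1: Both rings are cut at C5–C10 and C8–C9, back to the acyclic triene diester A1 (dimethyl (2E,4Z,10E)-4-(tert-butyldimethylsilyloxy)-6,6,10-trimethyldodeca-2,4,10-trienedioate). In the forward direction a chiral Lewis acid would promote an intramolecular Diels–Alder reaction of the C9=C10 enoate with the silyloxydiene, giving A2 (dimethyl (8β,9β)-6-(tert-butyldimethylsilyloxy)drim-6-ene-11,12-dioate).
- In its favour: on oxidation level and stereochemical directness it is stronger than the chosen route. Both carboxyl carbons are present from the start, C5, C8, C9 and C10 are set together, the trans fusion comes from the transition state, and neither hydrogenation nor C12 oxidation is needed.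
- Against it: the first bond joins a neopentyl diene terminus to a β,β-disubstituted enoate carbon, the second joins two carbons that are both α to esters, and the acid-labile silyl enol ether invites a stepwise Mukaiyama-type path. The catalyst has two ester carbonyls to choose from and must enforce one of several endo/exo and facial combinations. A1 itself needs a stereodefined (Z)-enol ether and an (E)-trisubstituted enoate on one chain, a synthesis of many steps before the risk is even reached.
- In comparison: the chosen route places its risk in a step whose precursors are bought, and its catalyst class is established for alkylated quinones.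

Alternative 2: The C9–C10 bond is cut, back to the δ-lactone A3 ((4R,6S)-4-[(tert-butyldimethylsilyloxy)methyl]-6-(2,6,6-trimethylcyclohex-1-en-1-yl)oxan-2-one). Its silyl ketene acetal would undergo a boat-type Claisen ring contraction to A4 ((8α,9α)-12-(tert-butyldimethylsilyloxy)drim-5-en-11-oic acid).
- In its favour: the quaternary C10 is made intramolecularly with chirality transfer from the carbinol carbon, which is a more predictable way to set C10 than an intermolecular cycloaddition.
- Against it: the new bond must form at a tetrasubstituted alkene carbon flanked by the gem-dimethyl group, within a strained boat array. A4 has lost the C6 oxygen (C6 becomes an alkene carbon), has both side chains on the α face, and has C12 at the alcohol level. C6 would have to be re-oxygenated and C5 set by an addition to the C5=C6 alkene, C8 and C9 would both have to be inverted, and C12 oxidised.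
- In comparison: the chosen route keeps the C6 oxygen from the quinone and needs only one correction, at C5.

Alternative 3: The C8–C12 and C9–C11 bonds are cut, back to A5 (11,12-dinordrim-8-en-6β-ol). A hydroxyl-tethered palladium–copper oxidative dicarbonylation in an alcohol would add an alkoxycarbonyl–palladium unit syn across C8=C9 from the β face and carbonylate the C9–palladium bond, giving A6 (methyl 6β-hydroxydrimane-11,12-dioate 12,6-lactone).
- In its favour: this is the most economical way to place both carboxyl carbons. The 6β-hydroxyl delivers them cis and β in one step, which is clearly better than the hydrogenation and the three-level oxidation of C12 in the chosen route.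
- Against it: the insertion must form a bond at C9 beside the quaternary C10 on the face of the axial methyl, through a bridged transition state; oxidation of the secondary alcohol by the oxidant competes; and A5 must first be made enantiopure with the trans fusion and the 6β-alcohol in place. The lactone A6 also ties O6 to C12, the very pairing that is hardest to undo in favour of the trienoate.
- In comparison: the chosen route offers a key step of firmer precedent with no precursor synthesis, at the price of a longer sequence after it.

Key step: step 1

**Assumptions.**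
- The (R)-configured catalyst is taken to give the (8aS) adduct 3, by the accepted binding model and by analogy with acrylate and quinone additions of this catalyst family. If the sense proves opposite, the catalyst from (S)-diphenylprolinol is used with no other change.
- Compounds 7–10 are written as the 9α-ester epimer expected to prevail at equilibrium. The 9β epimer reacts alike, and both converge in step 8.

## Route

Step 1
Reactants: 1 2,6-dimethyl-1,4-benzoquinone; 2 4-methylpenta-1,3-diene
Product: 3 (4aR,8aS)-2,5,5,8a-tetramethyl-4a,5,8,8a-tetrahydronaphthalene-1,4-dione (cis-fused)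
Conditions: (R)-3,3-diphenyl-1-(2-methylphenyl)tetrahydro-1H,3H-pyrrolo[1,2-c][1,3,2]oxazaborole (20 mol%), HN(SO2CF3)2 (18 mol%), 2 (5 equiv), CH2Cl2, −78 → −20 °C
Reagents that add atoms: none
Why: The protonated oxazaborolidine binds the more basic and less hindered C6 carbonyl of 1 (flanked by two CH groups) with the C5–H of the reacting alkene held near the ring oxygen of the catalyst, so that one of the two homotopic C5=C10 alkenes is presented with one face screened by an aryl group. The closest known reaction type is the chiral oxazaborolidinium-catalysed Diels–Alder reaction of alkyl-substituted 1,4-benzoquinones with acyclic dienes. The [4+2] process is concerted but strongly asynchronous: the unsubstituted terminus C1 of 2 bonds first to C10, the β-carbon of the activated enone, and the gem-dimethyl terminus C4 then closes onto C5. Ring A is closed as a six-membered carbocycle by suprafacial addition of the two diene termini to C10 and C5, not by cyclisation of a tether. C10 is set by the quinone face that the catalyst leaves open; C5 follows from the suprafacial addition and is therefore cis to the C10 methyl (corrected in step 4). Because each diene terminus carries two identical groups, endo and exo approach give the same product. The step needs orientation and face selectivity: the first follows from coordination at O6 and from the avoidance of a bond between two fully substituted carbons, the second from the single productive binding mode of the symmetric quinone.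

Step 2
Reactants: 3 (4aR,8aS)-2,5,5,8a-tetramethyl-4a,5,8,8a-tetrahydronaphthalene-1,4-dione
Product: 5 (4aR,8aS)-2,5,5,8a-tetramethyl-4-oxo-3,4,4a,5,8,8a-hexahydronaphthalen-1-yl trifluoromethanesulfonate, via lithium C9 enolate 4 (not isolated)
Conditions: LiBH(s-Bu)3 (1.05 equiv), THF, −78 °C; then PhN(SO2CF3)2, −78 → 0 °C
Reagents that add atoms: N-phenylbis(trifluoromethanesulfonimide), O=S(=O)(N(c1ccccc1)S(=O)(=O)C(F)(F)F)C(F)(F)F
Why: Conjugate reduction with enolate trapping (reductive triflation): the bulky borohydride should add hydride to C7, the unsubstituted β-carbon of the C9 enone, and the tetrasubstituted C9 enolate, which cannot equilibrate without a proton source, is sulfonylated on oxygen. The C6 ketone is kept for step 4.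

Step 3
Reactants: 5 (4aR,8aS)-2,5,5,8a-tetramethyl-4-oxo-3,4,4a,5,8,8a-hexahydronaphthalen-1-yl trifluoromethanesulfonate
Product: 6 methyl (4aR,8aS)-2,5,5,8a-tetramethyl-4-oxo-3,4,4a,5,8,8a-hexahydronaphthalene-1-carboxylate (methyl 6-oxo-5βH-drima-2,8-dien-11-oate)
Conditions: Pd(OAc)2 (5 mol%), PPh3 (10 mol%), CO (1 atm), MeOH, Et3N, DMF, 50 °C
Reagents that add atoms: carbon monoxide, [C-]#[O+]; methanol, CO
Why: Palladium-catalysed methoxycarbonylation of an enol triflate: oxidative addition, CO insertion and methanolysis form the C9–C11 bond. The ketone and the isolated ring A alkene are inert.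

Step 4
Reactants: 6 methyl (4aR,8aS)-2,5,5,8a-tetramethyl-4-oxo-3,4,4a,5,8,8a-hexahydronaphthalene-1-carboxylate
Product: 7 methyl (1R,4aS,8aS)-2,5,5,8a-tetramethyl-4-oxo-1,4,4a,5,8,8a-hexahydronaphthalene-1-carboxylate (methyl 6-oxo-9βH-drima-2,7-dien-11-oate; trans-fused, H5 α, ester α)
Conditions: NaOMe (0.5 equiv), MeOH, 25 °C, argon
Reagents that add atoms: none
Why: Base-mediated equilibration through the extended enolates: the alkene moves into conjugation with the C6 ketone, which makes C9 tetrahedral, and C5 should then epimerise to the trans fusion because the cis isomer would force an axial C4 methyl against C9 and its substituent. C9 should settle with the ester pseudoaxial on the α face, away from the C8 methyl, an arrangement open only to the trans isomer.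

Step 5
Reactants: 7 methyl (1R,4aS,8aS)-2,5,5,8a-tetramethyl-4-oxo-1,4,4a,5,8,8a-hexahydronaphthalene-1-carboxylate
Product: 8 methyl 6β-hydroxy-9βH-drima-2,7-dien-11-oate
Conditions: NaBH4, CeCl3·7H2O, MeOH, −40 °C
Reagents that add atoms: none
Why: Luche 1,2-reduction: hydride should enter C6 from the α face, opposite to the axial C10 and 4β methyl groups, and give the 6β (pseudoaxial) allylic alcohol. The ester is not touched.

Step 6
Reactants: 8 methyl 6β-hydroxy-9βH-drima-2,7-dien-11-oate
Product: 9 methyl 6β-(tert-butyldimethylsilyloxy)-9βH-drima-2,7-dien-11-oate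
Conditions: t-BuMe2SiOSO2CF3, 2,6-lutidine, CH2Cl2, 0 °C
Reagents that add atoms: tert-butyldimethylsilyl trifluoromethanesulfonate, CC(C)(C)[Si](C)(C)OS(=O)(=O)C(F)(F)F
Why: Silylation with the silyl triflate is needed for the crowded hydroxyl. The ether shields O6 through the oxidative and basic steps and further closes the β face of ring B.

Step 7
Reactants: 9 methyl 6β-(tert-butyldimethylsilyloxy)-9βH-drima-2,7-dien-11-oate
Product: 10 methyl 6β-(tert-butyldimethylsilyloxy)-12-hydroxy-9βH-drima-2,7-dien-11-oate
Conditions: SeO2 (0.5 equiv), t-BuOOH, CH2Cl2, 25 °C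
Reagents that add atoms: selenium dioxide, O=[Se]=O; tert-butyl hydroperoxide, CC(C)(C)OO
Why: Selenium dioxide allylic oxidation (ene reaction, then [2,3]-shift) at the more substituted end of the trisubstituted C7=C8 alkene: the methyl C12 should be preferred over the methine C9–H, which lies near the alkene plane beside the ester. The disubstituted ring A alkene has allylic hydrogens only on C1 and would require attack at the neopentyl C3.

Step 8
Reactants: 10 methyl 6β-(tert-butyldimethylsilyloxy)-12-hydroxy-9βH-drima-2,7-dien-11-oate
Product: 12 6β-(tert-butyldimethylsilyloxy)drima-2,8-dien-11,12-olide (lactone carbonyl C11 on C9, OCH2 C12 on C8), via conjugated hydroxy ester 11 (not isolated)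
Conditions: NaOMe (0.2 equiv), MeOH, 0 → 25 °C
Reagents that add atoms: none
Why: Methoxide moves the alkene to C8=C9 through the ester dienolate, which places the hydroxymethyl and ester groups cis, and transesterification closes the butenolide as an irreversible sink. The C9 centre is erased. In methanol the dienolate should be reprotonated faster than it can expel the C6 silyloxy group.

Step 9
Reactants: 12 6β-(tert-butyldimethylsilyloxy)drima-2,8-dien-11,12-olide
Product: 13 6β-(tert-butyldimethylsilyloxy)-8αH,9αH-drimane-11,12-olide (cis-fused lactone, C12 and C11 both β)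
Conditions: H2 (60 bar), Rh/Al2O3 (5%), EtOAc, 50 °C
Reagents that add atoms: none
Why: Heterogeneous hydrogenation: syn addition of hydrogen to the α face of the tetrasubstituted butenolide alkene, the β face being closed by the C10 methyl and the 6β-silyloxy group, should set C8 and C9 together with C12 and C11 β. The ring A alkene is reduced as well, and rhodium is chosen to avoid hydrogenolysis of the allylic C12–O bond.

Step 10
Reactants: 13 6β-(tert-butyldimethylsilyloxy)-8αH,9αH-drimane-11,12-olide
Product: 15 6β-(tert-butyldimethylsilyloxy)-8αH,9αH-drimane-11,12-dioic acid, via potassium hydroxy carboxylate 14 (not isolated)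
Conditions: KOH, t-BuOH/H2O, 60 °C; then KMnO4, 0 → 25 °C; NaHSO3, HCl to pH 3
Reagents that add atoms: potassium hydroxide, [K+].[OH-]; potassium permanganate, [K+].[O-][Mn](=O)(=O)=O; water, O
Why: Saponification opens the lactone to a hydroxy carboxylate that cannot re-close in base. Alkaline permanganate then oxidises the primary alcohol at C12 to the carboxylate, passing the aldehyde stage faster than C8 can enolise. No alkene is left, and the silyl ether is stable.

Step 11
Reactants: 15 6β-(tert-butyldimethylsilyloxy)-8αH,9αH-drimane-11,12-dioic acid
Product: 16 di-tert-butyl 6β-(tert-butyldimethylsilyloxy)-8αH,9αH-drimane-11,12-dioate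
Conditions: t-BuOC(=N-i-Pr)NH-i-Pr (4 equiv), CH2Cl2, 25 °C
Reagents that add atoms: O-tert-butyl-N,N'-diisopropylisourea, CC(C)NC(=NC(C)C)OC(C)(C)C
Why: Alkylation of the carboxylic acids on oxygen by the protonated isourea works on hindered acids under neutral conditions, so C8 is not disturbed. tert-Butyl esters are chosen because they should not acylate the neighbouring 6β-hydroxyl once it is freed.

Step 12
Reactants: 16 di-tert-butyl 6β-(tert-butyldimethylsilyloxy)-8αH,9αH-drimane-11,12-dioate
Product: 17 di-tert-butyl 6β-hydroxy-8αH,9αH-drimane-11,12-dioate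
Conditions: HF·pyridine, pyridine, THF, 0 → 25 °C
Reagents that add atoms: none
Why: Fluoride-mediated desilylation under weakly acidic, non-basic conditions, so that no alkoxide is formed next to the C12 ester. The tert-butyl esters are stable.

Step 13
Reactants: 17 di-tert-butyl 6β-hydroxy-8αH,9αH-drimane-11,12-dioate; 18 (2E,4E,6E)-octa-2,4,6-trienoic acid
Product: 20 di-tert-butyl 6β-[(2E,4E,6E)-octa-2,4,6-trienoyloxy]-8αH,9αH-drimane-11,12-dioate, via mixed anhydride 19 (not isolated)
Conditions: 18, 2,4,6-Cl3C6H2COCl, Et3N, toluene, 25 °C; then 17, 4-(dimethylamino)pyridine, toluene, 60 °C, dark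
Reagents that add atoms: none
Why: Yamaguchi esterification: the mixed anhydride is attacked at the trienoyl carbonyl by the pyridine catalyst and then by the crowded axial alcohol. No base strong enough to epimerise C8 is present.

Step 14
Reactants: 20 di-tert-butyl 6β-[(2E,4E,6E)-octa-2,4,6-trienoyloxy]-8αH,9αH-drimane-11,12-dioate
Product: 21 (1S,2S,4R,4aS,8aS)-5,5,8a-trimethyl-4-[(2E,4E,6E)-octa-2,4,6-trienoyloxy]decahydronaphthalene-1,2-dicarboxylic acid (target)
Conditions: CF3CO2H, CH2Cl2, 0 → 25 °C, dark
Reagents that add atoms: none
Why: Acidolysis of the tert-butyl esters by alkyl–oxygen cleavage releases the cis-diacid without touching the carbonyl carbons, so that C8 and C9 are not at risk. The trienoate and the C6 ester linkage should be stable to the acid.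

## Compound list

1 | 2,6-dimethyl-1,4-benzoquinone | CC1=CC(=O)C=C(C)C1=O | starting material
2 | 4-methylpenta-1,3-diene | C=CC=C(C)C | starting material
3 | (4aR,8aS)-2,5,5,8a-tetramethyl-4a,5,8,8a-tetrahydronaphthalene-1,4-dione | O=C1C=C(C)C(=O)[C@@]2(C)CC=CC(C)(C)[C@@H]12 | intermediate
4 | lithium (4aR,8aS)-2,5,5,8a-tetramethyl-4-oxo-3,4,4a,5,8,8a-hexahydronaphthalen-1-olate | O=C1CC(C)=C([O-])[C@@]2(C)CC=CC(C)(C)[C@@H]12.[Li+] | intermediate
5 | (4aR,8aS)-2,5,5,8a-tetramethyl-4-oxo-3,4,4a,5,8,8a-hexahydronaphthalen-1-yl trifluoromethanesulfonate | O=C1CC(C)=C(OS(=O)(=O)C(F)(F)F)[C@@]2(C)CC=CC(C)(C)[C@@H]12 | intermediate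
6 | methyl (4aR,8aS)-2,5,5,8a-tetramethyl-4-oxo-3,4,4a,5,8,8a-hexahydronaphthalene-1-carboxylate | O=C1CC(C)=C(C(=O)OC)[C@@]2(C)CC=CC(C)(C)[C@@H]12 | intermediate
7 | methyl (1R,4aS,8aS)-2,5,5,8a-tetramethyl-4-oxo-1,4,4a,5,8,8a-hexahydronaphthalene-1-carboxylate | O=C1C=C(C)[C@@H](C(=O)OC)[C@@]2(C)CC=CC(C)(C)[C@H]12 | intermediate
8 | methyl 6β-hydroxy-9βH-drima-2,7-dien-11-oate | O[C@@H]1C=C(C)[C@@H](C(=O)OC)[C@@]2(C)CC=CC(C)(C)[C@H]12 | intermediate
9 | methyl 6β-(tert-butyldimethylsilyloxy)-9βH-drima-2,7-dien-11-oate | CC(C)(C)[Si](C)(C)O[C@@H]1C=C(C)[C@@H](C(=O)OC)[C@@]2(C)CC=CC(C)(C)[C@H]12 | intermediate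
10 | methyl 6β-(tert-butyldimethylsilyloxy)-12-hydroxy-9βH-drima-2,7-dien-11-oate | CC(C)(C)[Si](C)(C)O[C@@H]1C=C(CO)[C@@H](C(=O)OC)[C@@]2(C)CC=CC(C)(C)[C@H]12 | intermediate
11 | methyl 6β-(tert-butyldimethylsilyloxy)-12-hydroxydrima-2,8-dien-11-oate | CC(C)(C)[Si](C)(C)O[C@@H]1CC(CO)=C(C(=O)OC)[C@@]2(C)CC=CC(C)(C)[C@H]12 | intermediate
12 | 6β-(tert-butyldimethylsilyloxy)drima-2,8-dien-11,12-olide | CC(C)(C)[Si](C)(C)O[C@@H]1CC2=C(C(=O)OC2)[C@@]3(C)CC=CC(C)(C)[C@H]13 | intermediate
13 | 6β-(tert-butyldimethylsilyloxy)-8αH,9αH-drimane-11,12-olide | CC(C)(C)[Si](C)(C)O[C@@H]1C[C@@H]2COC(=O)[C@@H]2[C@@]3(C)CCCC(C)(C)[C@H]13 | intermediate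
14 | potassium 6β-(tert-butyldimethylsilyloxy)-12-hydroxy-8αH,9αH-driman-11-oate | CC(C)(C)[Si](C)(C)O[C@@H]1C[C@H](CO)[C@H](C(=O)[O-])[C@@]2(C)CCCC(C)(C)[C@H]12.[K+] | intermediate
15 | 6β-(tert-butyldimethylsilyloxy)-8αH,9αH-drimane-11,12-dioic acid | CC(C)(C)[Si](C)(C)O[C@@H]1C[C@H](C(=O)O)[C@H](C(=O)O)[C@@]2(C)CCCC(C)(C)[C@H]12 | intermediate
16 | di-tert-butyl 6β-(tert-butyldimethylsilyloxy)-8αH,9αH-drimane-11,12-dioate | CC(C)(C)[Si](C)(C)O[C@@H]1C[C@H](C(=O)OC(C)(C)C)[C@H](C(=O)OC(C)(C)C)[C@@]2(C)CCCC(C)(C)[C@H]12 | intermediate
17 | di-tert-butyl 6β-hydroxy-8αH,9αH-drimane-11,12-dioate | O[C@@H]1C[C@H](C(=O)OC(C)(C)C)[C@H](C(=O)OC(C)(C)C)[C@@]2(C)CCCC(C)(C)[C@H]12 | intermediate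
18 | (2E,4E,6E)-octa-2,4,6-trienoic acid | C/C=C/C=C/C=C/C(=O)O | starting material
19 | (2E,4E,6E)-octa-2,4,6-trienoic 2,4,6-trichlorobenzoic anhydride | C/C=C/C=C/C=C/C(=O)OC(=O)c1c(Cl)cc(Cl)cc1Cl | intermediate
20 | di-tert-butyl 6β-[(2E,4E,6E)-octa-2,4,6-trienoyloxy]-8αH,9αH-drimane-11,12-dioate | C/C=C/C=C/C=C/C(=O)O[C@@H]1C[C@H](C(=O)OC(C)(C)C)[C@H](C(=O)OC(C)(C)C)[C@@]2(C)CCCC(C)(C)[C@H]12 | intermediate
21 | (1S,2S,4R,4aS,8aS)-5,5,8a-trimethyl-4-[(2E,4E,6E)-octa-2,4,6-trienoyloxy]decahydronaphthalene-1,2-dicarboxylic acid | C/C=C/C=C/C=C/C(=O)O[C@@H]1C[C@H](C(=O)O)[C@H](C(=O)O)[C@@]2(C)CCCC(C)(C)[C@H]12 | target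

## Step count and least certain steps

Total step count: 14. Longest linear sequence: 14 steps (from 1 and 2; 18 is bought and enters in step 13).

Step 1 (key step). The s-cis form of 2 is disfavoured by its cis terminal methyl. Under the strong cationic Lewis acid the diene may therefore react stepwise from its s-trans form, which leads to four- or five-membered adducts or to oligomerisation in place of ring A, and the slow reaction may erode the enantioselectivity. The fallback sets out from 1 and returns at 3, and uses a diene whose stepwise path also ends in ring A. Under the same catalyst, 1 is combined with 4-methyl-2-(triisopropylsilyloxy)penta-1,3-diene F1, made from the commercial enone of the same carbon skeleton with i-Pr3SiOSO2CF3 and Et3N. After the first bond, the C2–C3 bond of the silyloxy-stabilised intermediate can rotate, so that concerted or stepwise closure both give (4aR,8aS)-2,5,5,8a-tetramethyl-7-(triisopropylsilyloxy)-4a,5,8,8a-tetrahydronaphthalene-1,4-dione F2. C4F9SO2F with Bu4NF converts the silyl enol ether regiospecifically into the corresponding 7-yl nonafluorobutanesulfonate F3. Pd(OAc)2, PPh3, HCO2H and Bu3N in DMF then replace the sulfonate by hydrogen and give 3.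

Step 2. The hydride may add to the C6 carbonyl in place of C7, or proton exchange may move the enolate to the C6 ketone before sulfonylation, giving a regioisomeric triflate. The fallback sets out from 3 and returns at 5. [(Ph3P)CuH]6 with t-BuMe2SiCl in benzene reduces the enedione strictly in the conjugate sense and traps the enolate as (4aR,8aS)-1-(tert-butyldimethylsilyloxy)-2,5,5,8a-tetramethyl-4a,5,8,8a-tetrahydronaphthalen-4(3H)-one F4. CsF with PhN(SO2CF3)2 in 1,2-dimethoxyethane then exchanges silicon for the triflyl group in the presence of the sulfonylating agent and gives 5.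

Step 4. The equilibrium may leave a large share of the cis-fused isomer if the penalty for the cis form is smaller than argued. The fallback sets out from 7 (as the mixture) and returns at 7. [(Ph3P)CuH]6 in wet benzene reduces the enone to methyl 6-oxo-8αH,9βH-drim-2-en-11-oate F5 (the C8 configuration is immaterial). With C7 and C9 both tetrahedral, the cis isomer suffers two methyl clashes, and mild base (K2CO3, MeOH) should equilibrate C5 to the trans fusion without touching the ester-bearing C9. 2-Iodoxybenzoic acid in DMSO/toluene at 70 °C then restores the C7=C8 enone, the only direction in which the ketone can be dehydrogenated, and gives 7.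

Step 9. The crowded tetrasubstituted alkene may be hydrogenated incompletely or may lose the allylic C12–O bond by hydrogenolysis, and the strain built up as C12 moves between O6 and the C10 methyl may slow the α-face addition. The fallback sets out from 10 and returns at 13, and avoids the tetrasubstituted alkene. [Ir(cod)(PCy3)(py)]PF6 and H2 in CH2Cl2 reduce the trisubstituted C7=C8 alkene (and the ring A alkene) of 10 from the α face, guided by the hydroxyl and the α ester, to methyl 6β-(tert-butyldimethylsilyloxy)-12-hydroxy-8αH,9βH-driman-11-oate F6. NaOMe in MeOH at 40 °C then epimerises C9 to the equatorial β ester, which is drained by lactonisation with the 8β-hydroxymethyl group to give 13.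

Step 13. Acylation of the axial hydroxyl, which is flanked by two methyl groups and the C12 ester, may be slow enough for lactonisation onto C12 with loss of tert-butanol, or for deconjugation of the activated trienoate, to take over. The fallback sets out from 17 and returns at 20. The small and more reactive diethylphosphonoacetic acid is coupled with dicyclohexylcarbodiimide and 4-(dimethylamino)pyridine at 0 °C to give di-tert-butyl 6β-[(diethoxyphosphoryl)acetoxy]-8αH,9αH-drimane-11,12-dioate F7. A Horner–Wadsworth–Emmons reaction with (2E,4E)-hexa-2,4-dienal (LiCl, i-Pr2NEt, MeCN) then builds the 2E alkene and gives 20.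

## Further compounds

F1 | step 1 | 4-methyl-2-(triisopropylsilyloxy)penta-1,3-diene | C=C(O[Si](C(C)C)(C(C)C)C(C)C)C=C(C)C
F2 | step 1 | (4aR,8aS)-2,5,5,8a-tetramethyl-7-(triisopropylsilyloxy)-4a,5,8,8a-tetrahydronaphthalene-1,4-dione | O=C1C=C(C)C(=O)[C@@]2(C)CC(O[Si](C(C)C)(C(C)C)C(C)C)=CC(C)(C)[C@@H]12
F3 | step 1 | (4aR,8aS)-2,5,5,8a-tetramethyl-1,4-dioxo-1,4,4a,5,8,8a-hexahydronaphthalen-7-yl nonafluorobutane-1-sulfonate | O=C1C=C(C)C(=O)[C@@]2(C)CC(OS(=O)(=O)C(F)(F)C(F)(F)C(F)(F)C(F)(F)F)=CC(C)(C)[C@@H]12
F4 | step 2 | (4aR,8aS)-1-(tert-butyldimethylsilyloxy)-2,5,5,8a-tetramethyl-4a,5,8,8a-tetrahydronaphthalen-4(3H)-one | O=C1CC(C)=C(O[Si](C)(C)C(C)(C)C)[C@@]2(C)CC=CC(C)(C)[C@@H]12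
F5 | step 4 | methyl 6-oxo-8αH,9βH-drim-2-en-11-oate | O=C1C[C@H](C)[C@@H](C(=O)OC)[C@@]2(C)CC=CC(C)(C)[C@H]12
F6 | step 9 | methyl 6β-(tert-butyldimethylsilyloxy)-12-hydroxy-8αH,9βH-driman-11-oate | CC(C)(C)[Si](C)(C)O[C@@H]1C[C@H](CO)[C@@H](C(=O)OC)[C@@]2(C)CCCC(C)(C)[C@H]12
F7 | step 13 | di-tert-butyl 6β-[(diethoxyphosphoryl)acetoxy]-8αH,9αH-drimane-11,12-dioate | CCOP(=O)(OCC)CC(=O)O[C@@H]1C[C@H](C(=O)OC(C)(C)C)[C@H](C(=O)OC(C)(C)C)[C@@]2(C)CCCC(C)(C)[C@H]12
A1 | alternative 1 | dimethyl (2E,4Z,10E)-4-(tert-butyldimethylsilyloxy)-6,6,10-trimethyldodeca-2,4,10-trienedioate | COC(=O)/C=C/C(O[Si](C)(C)C(C)(C)C)=C/C(C)(C)CCC/C(C)=C/C(=O)OC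
A2 | alternative 1 | dimethyl (8β,9β)-6-(tert-butyldimethylsilyloxy)drim-6-ene-11,12-dioate | CC(C)(C)[Si](C)(C)OC1=C[C@H](C(=O)OC)[C@H](C(=O)OC)[C@@]2(C)CCCC(C)(C)[C@H]12
A3 | alternative 2 | (4R,6S)-4-[(tert-butyldimethylsilyloxy)methyl]-6-(2,6,6-trimethylcyclohex-1-en-1-yl)oxan-2-one | O=C1C[C@H](CO[Si](C)(C)C(C)(C)C)C[C@H](O1)C1=C(C)CCCC1(C)C
A4 | alternative 2 | (8α,9α)-12-(tert-butyldimethylsilyloxy)drim-5-en-11-oic acid | C1C[C@@H](CO[Si](C)(C)C(C)(C)C)[C@@H](C(=O)O)[C@@]2(C)CCCC(C)(C)C2=1
A5 | alternative 3 | 11,12-dinordrim-8-en-6β-ol | O[C@@H]1CC=C[C@@]2(C)CCCC(C)(C)[C@H]12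
A6 | alternative 3 | methyl 6β-hydroxydrimane-11,12-dioate 12,6-lactone | O=C1O[C@@H]2C[C@H]1[C@H](C(=O)OC)[C@@]3(C)CCCC(C)(C)[C@H]23
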